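The numbers are assumed; no experiment stands behind them.

A ratio of two free base to one electrophile coupled was where I began, since this flask is charged with protonated nucleophile.

electrophile 0.13 M; protonated nucleophile 0.169 M; time 40 min

    electrophile + nucleophile ⇌ acid set free + target (K1 = 0.59, k1 = 6.5 L mol⁻¹ min⁻¹)
    nucleophile + acid set free ⇌ protonated nucleophile, settled at all times (K2 = 23000 L mol⁻¹)
    acid set free + free base ⇌ salt of the base, settled at all times (K3 = 2.5 × 10⁵ L mol⁻¹)
    electrophile + target → side product (k4 = 0.052 L mol⁻¹ min⁻¹)
    electrophile ⇌ dormant form (K5 = 0.89, k5 = 0.015 min⁻¹)

- the concentration of free base at which the part of the electrophile that has reacted at 40 min is just 95%, in M

- percentages count the electrophile that a species holds: one side product counts as two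
- the amount of free base is what is sought; it is there from the start
- run time (flask): 40 min

1. I reckoned that each coupling took one free base to release a nucleophile and a second to hold the acid set free, since the free base binds acid more strongly than the nucleophile does.

2. I dropped the side product because the half-life of 0.82 min for nucleophile by step 1 (forward rate alone) was far shorter than the 100 min for target by the side step, both with the other concentrations as charged.

3. I read "reacted" as no longer electrophile, so the dormant form counted as reacted, and I assumed step 5 at balance, which set it at 0.89 times the electrophile left. My answer for the flask as asked was 0.235 M: the base bill, twice the electrophile that must couple once the leftover electrophile and its dormant form are subtracted from the charge.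

4. I compared a neighbouring flask with the same free base but half the protonated nucleophile. Its 0.0845 M of nucleophile is less than the electrophile, and its bill, twice that nucleophile, is 0.169 M, less than my 0.235 M, so I took nucleophile as the limiting reagent there; in the flask as asked my bill is less than twice the electrophile, so I took base as the limiting reagent. Splitting the uncoupled electrophile between electrophile and dormant form, I expected 81.5% reacted there.

5. The forecast was 0.262 M, above my bill, and it differed from me at the start: “Treat dormant electrophile as unreacted”.

6. The simulation gave 0.242 M, so the forecast held within its margin, and my bill was 97.1% of that value. The neighbouring flask reached 80.9% against my 81.5%. In the flask as asked, the relaxation half-life of step 1 by that step alone at 40.0 min, both ways together, was 0.518 min, much shorter than the run of 40 min, and that step had 95% of its turnover up to 40.0 min behind it after 8.00 min. At 40.0 min the half-life of target by the side step was far longer than that relaxation, at 34 h.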